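The seven-membered ring of the trans-fused hydroazulene (C1, C5, C6, C7, C8, C9, C10; guaiane locants, C1′ = benzylic carbon) is cut into the five-carbon arc C8–C7–C6–C5–C1 and the two-carbon unit C9–C10. A rhodium-catalysed (5+2) cycloaddition of a vinylcyclopropane (cyclopentene C1=C5 bearing a trans-cyclopropane C6–C7–C8) with 1-(trimethylsilyl)propyne forms C8–C9 and C1–C10 in one operation and transfers the cyclopropane configuration to C1. It exploits the unsubstituted C8 methylene beside the C7 stereocentre and the methyl-bearing C10. The hydroxyethyl group on C7 then directs hydrogenation at C5 and becomes the isopropenyl group; the arene is formylated and unmasked last.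

Key step: step 10

Remark on faces: β is the face of H-1; the target has H-1 β, H-5 α, 4-CH3 β, the C4 side chain α, the C7 isopropenyl α, 10-OH β and 10-CH3 α.
Remark on step 2: the ligand antipode that delivers the (4R)-lactone is assumed to be (S)-DTBM-SEGPHOS; if the sense is opposite, the other antipode is taken.

Step 1
Reactants: 1 3,5-dimethoxyphenol; 2 ethyl 5-methyl-3-oxohexanoate
Product: 3 5,7-dimethoxy-4-(2-methylpropyl)-2H-chromen-2-one
Conditions: H2SO4 (75%), 0 °C → rt
Reagents that add atoms: none
Why: Pechmann condensation (transesterification, then intramolecular hydroxyalkylation ortho to the phenol oxygen and dehydration); the two ortho positions are equivalent and no stereocentre is formed.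

Step 2
Reactants: 3 5,7-dimethoxy-4-(2-methylpropyl)-2H-chromen-2-one
Product: 4 (4R)-5,7-dimethoxy-4-(2-methylpropyl)chroman-2-one
Conditions: Cu(OAc)2·H2O (5 mol%), (S)-DTBM-SEGPHOS (5 mol%), (EtO)2MeSiH, t-BuOH, toluene, rt
Reagents that add atoms: none
Why: Copper hydride-catalysed asymmetric conjugate reduction of the β,β-disubstituted coumarin; the chiral bisphosphine–copper hydride adds hydride to one enantioface of C4 and so sets the future C1′ centre, while t-BuOH protonates the copper enolate and limits 1,2-reduction.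

Step 3
Reactants: 4 (4R)-5,7-dimethoxy-4-(2-methylpropyl)chroman-2-one
Product: 5 trans-3-methyl lactone (3-CH3 anti to 4-isobutyl)
Conditions: LiHMDS, THF, −78 °C; MeI
Reagents that add atoms: iodomethane, CI
Why: Lactone enolate alkylation; the 4-isobutyl group, held pseudoaxial by the peri 5-methoxy group, shields one face, so the methyl group should enter trans to it.

Step 4
Reactants: 5 trans-3-methyl lactone; 6 1,3-diiodopropane
Product: 7 3-(3-iodopropyl)-3-methyl lactone (iodopropyl anti to 4-isobutyl)
Conditions: LiHMDS, THF–DMPU, −78 → −30 °C; 6 (5 equiv)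
Reagents that add atoms: none
Why: Second enolate alkylation, which creates the quaternary centre C4; the electrophile again enters anti to the isobutyl group, leaving the chain trans and the methyl cis to isobutyl (the C4/C1′ relationship of the target), and the excess of 6 suppresses double alkylation.

Step 5
Reactants: 7 3-(3-iodopropyl)-3-methyl lactone
Product: 10 2-methyl-2-[3-methyl-1-(2,4,6-trimethoxyphenyl)butyl]cyclopentan-1-one, via alkyllithium 8 (not isolated), via lithium phenoxide 9 (not isolated)
Conditions: t-BuLi (2.1 equiv), Et2O–pentane, −78 °C → rt; then MeI, DMPU, rt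
Reagents that add atoms: iodomethane, CI
Why: Iodine–lithium exchange followed by 5-exo intramolecular acyl substitution on the aryl ester (Parham-type cyclisation) expels the phenoxide and closes the cyclopentanone, the phenoxide is O-methylated in the same flask, and neither stereocentre is touched because C4 cannot enolise.

Step 6
Reactants: 10 2-methyl-2-[3-methyl-1-(2,4,6-trimethoxyphenyl)butyl]cyclopentan-1-one
Product: 11 5-methyl-5-[3-methyl-1-(2,4,6-trimethoxyphenyl)butyl]cyclopent-1-en-1-yl trifluoromethanesulfonate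
Conditions: KHMDS, THF, −78 °C; PhNTf2, −78 → 0 °C
Reagents that add atoms: N-phenylbis(trifluoromethanesulfonimide), O=S(=O)(N(c1ccccc1)S(=O)(=O)C(F)(F)F)C(F)(F)F
Why: Enol triflate formation; the ketone can enolise only toward C1 because C4 is quaternary, so a single C1=C5 enol triflate should result.

Step 7
Reactants: 12 (R)-but-3-yn-2-ol
Product: 13 (2R,3E)-4-(4,4,5,5-tetramethyl-1,3,2-dioxaborolan-2-yl)but-3-en-2-ol
Conditions: CuCl (5 mol%), Xantphos (5 mol%), NaOt-Bu (10 mol%), B2pin2, MeOH, THF, rt
Reagents that add atoms: bis(pinacolato)diboron, CC1(C)OB(OC1(C)C)B1OC(C)(C)C(C)(C)O1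
Why: Copper-catalysed formal hydroboration (syn borylcupration of the terminal alkyne with boron at the terminal carbon, then protonation by methanol) gives the E-alkenylboronate and leaves the carbinol centre untouched.

Step 8
Reactants: 13 (2R,3E)-4-(4,4,5,5-tetramethyl-1,3,2-dioxaborolan-2-yl)but-3-en-2-ol
Product: 14 (1R)-1-[(1R,2R)-2-(4,4,5,5-tetramethyl-1,3,2-dioxaborolan-2-yl)cyclopropyl]ethan-1-ol
Conditions: Et2Zn, CH2I2, CH2Cl2, −10 °C → rt
Reagents that add atoms: diiodomethane, ICI
Why: Hydroxyl-directed Simmons–Smith cyclopropanation (Furukawa variant), stereospecific for the E-alkene (trans-cyclopropane); the zinc alkoxide delivers CH2 to the face syn to oxygen in the conformer with the carbinol hydrogen eclipsing the alkene, so the (R)-carbinol should set the (1R,2R)-cyclopropane, i.e. the C7 configuration of the target.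

Step 9
Reactants: 11 5-methyl-5-[3-methyl-1-(2,4,6-trimethoxyphenyl)butyl]cyclopent-1-en-1-yl trifluoromethanesulfonate; 14 (1R)-1-[(1R,2R)-2-(4,4,5,5-tetramethyl-1,3,2-dioxaborolan-2-yl)cyclopropyl]ethan-1-ol
Product: 15 vinylcyclopropane carbinol (cyclopentene C1=C5 bearing the trans-cyclopropane at C5)
Conditions: Pd(dppf)Cl2 (10 mol%), Cs2CO3, dioxane–H2O, 90 °C
Reagents that add atoms: none
Why: Suzuki–Miyaura coupling of the alkenyl triflate with the cyclopropylboronate; transmetalation and reductive elimination at the cyclopropyl carbon proceed with retention, so the trans-cyclopropane and all other centres are kept.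

Step 10
Reactants: 15 vinylcyclopropane carbinol; 16 trimethyl(prop-1-yn-1-yl)silane
Product: 17 silyl diene cycloadduct (C5=C6 and C9=C10; SiMe3 on C9; CH3 on C10; H-1 β)
Conditions: [Rh(CO)2Cl]2 (5 mol%), 16 (4 equiv), ClCH2CH2Cl, 80 °C
Reagents that add atoms: none
Why: Monovalent rhodium binds the C1=C5 alkene and cleaves the less substituted cyclopropane bond C6–C8 to a σ,π-allyl rhodacycle; the alkyne inserts into the Rh–C1 bond through its methyl-bearing carbon (the bulky silyl-bearing carbon stays on rhodium, away from the first-formed bond), and reductive elimination joins that carbon to C8. The closest known reaction is the rhodium-catalysed intermolecular (5+2) cycloaddition of vinylcyclopropanes with alkynes. The seven-membered ring closes as an untethered (5+2) cycloaddition between the arc C8–C7–C6–C5–C1 and the alkyne. C1 is the only new stereocentre: rhodium and C8 lie on the alkene face fixed by the configuration of C6, so the trans-cyclopropane should place H-1 cis to H-7 (chirality transfer), while C7 is retained and C4 and C1′ are bystanders. The step needs cleavage of C6–C8 over C6–C7 (secured by the trans, non-conjugating hydroxyethyl group), the alkyne orientation (secured by SiMe3 against CH3) and a reactive s-cis conformer (favoured because the quaternary C4 beside C5 turns the cyclopropane toward C1).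

Step 11
Reactants: 17 silyl diene cycloadduct
Product: 18 trans-fused silyl alkene (H-5 α; C9=C10 kept)
Conditions: [Ir(cod)(PCy3)(py)]PF6 (10 mol%), H2 (1 atm), CH2Cl2, rt
Reagents that add atoms: none
Why: Hydroxyl-directed hydrogenation (Crabtree catalyst): iridium bound to the hydroxyl of the α-oriented side chain at C7 delivers H2 to the α face of the homoallylic C5=C6 bond, which should give H-5 α (trans ring fusion) against the steric bias, while the tetrasubstituted silylated C9=C10 bond is too hindered to react.

Step 12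
Reactants: 18 trans-fused silyl alkene
Product: 19 trans-fused C9=C10 alkene carbinol
Conditions: CF3CO2H, CH2Cl2, 0 °C; aq. NaHCO3
Reagents that add atoms: none
Why: Protodesilylation of the vinylsilane: ipso protonation at C9 gives a tertiary β-silyl cation at C10 that loses silicon, so the C9=C10 bond stays in place and no stereocentre is affected.

Step 13
Reactants: 19 trans-fused C9=C10 alkene carbinol
Product: 20 diol (10β-OH and 10α-CH3)
Conditions: Co(acac)2 (20 mol%), PhSiH3, O2 (1 atm), THF, rt
Reagents that add atoms: dioxygen, O=O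
Why: Mukaiyama hydration (hydrogen-atom transfer from a cobalt hydride to C9, then capture of the tertiary C10 radical by O2 and reduction of the peroxide): Markovnikov by radical stability, and O2 should approach the β face, syn to H-1 and away from the C2 methylene and the α-oriented C7 side chain.

Step 14
Reactants: 20 diol
Product: 21 7α-acetyl 10β-alcohol
Conditions: Dess–Martin periodinane, NaHCO3, CH2Cl2, 0 °C → rt
Reagents that add atoms: none
Why: Dess–Martin oxidation converts only the secondary carbinol to the methyl ketone; the tertiary alcohol cannot be oxidised and the buffered medium protects C7.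

Step 15
Reactants: 21 7α-acetyl 10β-alcohol
Product: 22 7α-isopropenyl 10β-alcohol (trimethoxyphenyl series)
Conditions: Ph3PCH3Br, KOt-Bu, THF, 0 °C → rt
Reagents that add atoms: methyltriphenylphosphonium bromide, C[P+](c1ccccc1)(c1ccccc1)c1ccccc1.[Br-]
Why: Wittig methylenation of the methyl ketone gives the isopropenyl group; excess ylide tolerates the tertiary alkoxide and the C7 side chain should stay in its configuration at low temperature.

Step 16
Reactants: 22 7α-isopropenyl 10β-alcohol
Product: 24 tri-O-methyl ether of the target, via monoformyl lithium aminoalkoxide 23 (not isolated)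
Conditions: n-BuLi (2.2 equiv), TMEDA, THF, 0 °C; DMF (1.0 equiv); n-BuLi (1.5 equiv), 0 °C; DMF (excess); aq. HCl
Reagents that add atoms: N,N-dimethylformamide, CN(C)C=O
Why: Directed ortho-lithiation then formylation: each free ring position lies between two methoxy groups and is lithiated in turn, the first aldehyde staying masked as its lithium α-amino alkoxide until work-up, and the alkoxide and the isopropenyl group are inert.

Step 17
Reactants: 24 tri-O-methyl ether of the target
Product: 25 CNP0594576.1
Conditions: LiSC6H4CH3-p (from p-thiocresol and n-BuLi), HMPA–toluene, 110 °C; aq. HCl, 0 °C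
Reagents that add atoms: none
Why: SN2 O-demethylation by the arenethiolate; each methoxy group is activated by an ortho or para formyl group, and the non-acidic medium spares the tertiary alcohol and the isopropenyl group.

Compound list
1 | 3,5-dimethoxyphenol | COc1cc(O)cc(OC)c1 | starting material
2 | ethyl 5-methyl-3-oxohexanoate | CCOC(=O)CC(=O)CC(C)C | starting material
3 | 5,7-dimethoxy-4-(2-methylpropyl)-2H-chromen-2-one | COc1cc(OC)c2c(c1)oc(=O)cc2CC(C)C | intermediate
4 | (4R)-5,7-dimethoxy-4-(2-methylpropyl)chroman-2-one | COc1cc(OC)c2c(c1)OC(=O)C[C@H]2CC(C)C | intermediate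
5 | 5,7-dimethoxy-3-methyl-4-(2-methylpropyl)chroman-2-one, 3-CH3 trans to 4-isobutyl, C4 as in 4 | COc1cc(OC)c2c(c1)OC(=O)[C@H](C)[C@H]2CC(C)C | intermediate
6 | 1,3-diiodopropane | ICCCI | starting material
7 | 3-(3-iodopropyl)-5,7-dimethoxy-3-methyl-4-(2-methylpropyl)chroman-2-one, iodopropyl trans and CH3 cis to 4-isobutyl | COc1cc(OC)c2c(c1)OC(=O)[C@](C)(CCCI)[C@H]2CC(C)C | intermediate
8 | 3-(3-lithiopropyl) analogue of 7 | COc1cc(OC)c2c(c1)OC(=O)[C@](C)(CCC[Li])[C@H]2CC(C)C | intermediate
9 | lithium 3,5-dimethoxy-2-[3-methyl-1-(1-methyl-2-oxocyclopentyl)butyl]phenoxide, centres as in 10 | O=C1CCC[C@]1(C)[C@@H](CC(C)C)c1c(O[Li])cc(OC)cc1OC | intermediate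
10 | 2-methyl-2-[3-methyl-1-(2,4,6-trimethoxyphenyl)butyl]cyclopentan-1-one, ring C2 (= C4) and side-chain C1 (= C1′) configured as in 25 | O=C1CCC[C@]1(C)[C@@H](CC(C)C)c1c(OC)cc(OC)cc1OC | intermediate
11 | 5-methyl-5-[3-methyl-1-(2,4,6-trimethoxyphenyl)butyl]cyclopent-1-en-1-yl trifluoromethanesulfonate, centres as in 10 | O=S(=O)(OC1=CCC[C@]1(C)[C@@H](CC(C)C)c1c(OC)cc(OC)cc1OC)C(F)(F)F | intermediate
12 | (R)-but-3-yn-2-ol | C#C[C@@H](C)O | starting material
13 | (2R,3E)-4-(4,4,5,5-tetramethyl-1,3,2-dioxaborolan-2-yl)but-3-en-2-ol | C[C@@H](O)/C=C/B1OC(C)(C)C(C)(C)O1 | intermediate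
14 | (1R)-1-[(1R,2R)-2-(4,4,5,5-tetramethyl-1,3,2-dioxaborolan-2-yl)cyclopropyl]ethan-1-ol (trans-cyclopropane) | C[C@@H](O)[C@@H]1C[C@H]1B1OC(C)(C)C(C)(C)O1 | intermediate
15 | (1R)-1-[(1R,2R)-2-{5-methyl-5-[3-methyl-1-(2,4,6-trimethoxyphenyl)butyl]cyclopent-1-en-1-yl}cyclopropyl]ethan-1-ol (trans-cyclopropane; C4 and C1′ as in 25) | C[C@@H](O)[C@@H]1C[C@H]1C1=CCC[C@]1(C)[C@@H](CC(C)C)c1c(OC)cc(OC)cc1OC | intermediate
16 | trimethyl(prop-1-yn-1-yl)silane | CC#C[Si](C)(C)C | starting material
17 | guaiane-numbered bicyclo[5.3.0]deca-5,9-diene with H-1 β, 4β-CH3, 4α-[3-methyl-1-(2,4,6-trimethoxyphenyl)butyl] (C1′ as in 25), 7α-[(1R)-1-hydroxyethyl], 10-CH3 and 9-Si(CH3)3 | C[C@@H](O)[C@@H]1CC([Si](C)(C)C)=C(C)[C@@H]2CC[C@](C)([C@@H](CC(C)C)c3c(OC)cc(OC)cc3OC)C2=C1 | intermediate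
18 | as 17 with C5–C6 saturated, H-5 α (trans ring fusion), C9=C10 and 9-Si(CH3)3 kept | C[C@@H](O)[C@@H]1CC([Si](C)(C)C)=C(C)[C@@H]2CC[C@](C)([C@@H](CC(C)C)c3c(OC)cc(OC)cc3OC)[C@H]2C1 | intermediate
19 | as 18 with hydrogen in place of silicon at C9 (trans-fused 9-ene, 10-CH3) | C[C@@H](O)[C@@H]1CC=C(C)[C@@H]2CC[C@](C)([C@@H](CC(C)C)c3c(OC)cc(OC)cc3OC)[C@H]2C1 | intermediate
20 | saturated trans-fused diol: 10β-OH, 10α-CH3, 7α-[(1R)-1-hydroxyethyl], other centres as in 18 | C[C@@H](O)[C@@H]1CC[C@@](C)(O)[C@@H]2CC[C@](C)([C@@H](CC(C)C)c3c(OC)cc(OC)cc3OC)[C@H]2C1 | intermediate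
21 | 7α-acetyl analogue of 20 (10β-OH retained) | CC(=O)[C@@H]1CC[C@@](C)(O)[C@@H]2CC[C@](C)([C@@H](CC(C)C)c3c(OC)cc(OC)cc3OC)[C@H]2C1 | intermediate
22 | 7α-(prop-1-en-2-yl) analogue of 21: the target skeleton with a 2,4,6-trimethoxyphenyl ring and no formyl groups | C=C(C)[C@@H]1CC[C@@](C)(O)[C@@H]2CC[C@](C)([C@@H](CC(C)C)c3c(OC)cc(OC)cc3OC)[C@H]2C1 | intermediate
23 | dilithium salt of 22 bearing a CH(OLi)N(CH3)2 group at one free ring position | C=C(C)[C@@H]1CC[C@@](C)(O[Li])[C@@H]2CC[C@](C)([C@@H](CC(C)C)c3c(OC)c(C(O[Li])N(C)C)c(OC)cc3OC)[C@H]2C1 | intermediate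
24 | 2,4,6-trimethoxy-5-substituted benzene-1,3-dicarbaldehyde: tri-O-methyl ether of 25 | C=C(C)[C@@H]1CC[C@@](C)(O)[C@@H]2CC[C@](C)([C@@H](CC(C)C)c3c(OC)c(C=O)c(OC)c(C=O)c3OC)[C@H]2C1 | intermediate
25 | 2,4,6-trihydroxy-5-{(1R)-1-[(1R,4S,5S,7R,10R)-10-hydroxy-4,10-dimethyl-7-(prop-1-en-2-yl)bicyclo[5.3.0]decan-4-yl]-3-methylbutyl}benzene-1,3-dicarbaldehyde (guaiane locants), CNP0594576.1 | C=C(C)[C@@H]1CC[C@@](C)(O)[C@@H]2CC[C@](C)([C@@H](CC(C)C)c3c(O)c(C=O)c(O)c(C=O)c3O)[C@H]2C1 | target

Total step count: 17. Longest linear sequence: 15 steps (steps 1–6 and 9–17); steps 7 and 8 form the two-step side branch to 14.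

Steps most likely to fail

Step 10. Alkyne insertion at the hindered, ring-bound C1 terminus may be slow, so that isomerisation of the vinylcyclopropane or the opposite alkyne orientation takes over. The fallback makes the cycloaddition intramolecular through a temporary silicon tether. It sets out from 15: the hydroxyl is silylated with chloro(dimethyl)(prop-1-yn-1-yl)silane (made from Me2SiCl2 and 1-propynylmagnesium bromide; imidazole, CH2Cl2) to give the alkynylsilyl ether F1. [Rh(CO)2Cl]2 in ClCH2CH2Cl then closes the seven-membered ring to the bridged cyclic siloxane F2, in which the tether forces silicon onto C9 and the methyl group onto C10. MeLi in Et2O opens the Si–O bond to the trimethylsilyl carbinol, and the route is rejoined at 17.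

Step 11. The α face of C5=C6 is crowded by the C4 side chain, so the directed delivery may lose to undirected β-face addition (cis ring fusion) or the catalyst may not turn over. The fallback gives up hydroxyl direction for a radical hydrogenation under product-stability control: from 17, Mn(dpm)3, PhSiH3 and t-BuOOH in i-PrOH transfer a hydrogen atom to C6 and reduce the tertiary C5 radical toward the trans ring fusion, in which C6 avoids the α-oriented C4 side chain; the tetrasubstituted vinylsilane should not react. The route is rejoined at 18 (no new compound, F0).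

Step 16. The second lithiation may be incomplete or the masked first aldehyde may be lost, leaving a monoaldehyde. The fallback brings in both formyl carbons through aryl bromides. It sets out from 20: NBS (2 equiv, MeCN, 0 °C) should brominate both free ring positions to give the dibromo diol F3. Dess–Martin oxidation gives the dibromo methyl ketone F4 and Wittig methylenation the dibromo isopropenyl alcohol F5. Excess t-BuLi (THF, −78 °C) followed by DMF converts both C–Br bonds into formyl groups, and the route is rejoined at 24.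

Further compounds
F1 | step 10 | dimethyl(prop-1-yn-1-yl)silyl ether of 15 | CC#C[Si](C)(C)O[C@H](C)[C@@H]1C[C@H]1C1=CCC[C@]1(C)[C@@H](CC(C)C)c1c(OC)cc(OC)cc1OC
F2 | step 10 | bridged cyclic siloxane cycloadduct (O–Si(CH3)2 links the C11 oxygen to C9; C5=C6 and C9=C10) | C[C@H]1O[Si](C)(C)C2=C(C)[C@@H]3CC[C@](C)([C@@H](CC(C)C)c4c(OC)cc(OC)cc4OC)C3=C[C@H]1C2
F0 | step 11 | none | none
F3 | step 16 | 3,5-dibromo-2,4,6-trimethoxyphenyl analogue of 20 | C[C@@H](O)[C@@H]1CC[C@@](C)(O)[C@@H]2CC[C@](C)([C@@H](CC(C)C)c3c(OC)c(Br)c(OC)c(Br)c3OC)[C@H]2C1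
F4 | step 16 | 3,5-dibromo-2,4,6-trimethoxyphenyl analogue of 21 | CC(=O)[C@@H]1CC[C@@](C)(O)[C@@H]2CC[C@](C)([C@@H](CC(C)C)c3c(OC)c(Br)c(OC)c(Br)c3OC)[C@H]2C1
F5 | step 16 | 3,5-dibromo-2,4,6-trimethoxyphenyl analogue of 22 | C=C(C)[C@@H]1CC[C@@](C)(O)[C@@H]2CC[C@](C)([C@@H](CC(C)C)c3c(OC)c(Br)c(OC)c(Br)c3OC)[C@H]2C1
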